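The chroman is disconnected at the aryl ether bond O1–C8a. This leaves C2, with its methyl, vinyl, oxygen and the C3–C4 ethylene arm, as the untouched carbinol carbon of (R)-linalool, and turns the phenol ring into a benzoquinone. The key step uses the fact that C8a is then a quinone carbonyl carbon within six-membered reach of the tertiary hydroxyl: 1,2-addition closes the pyran ring, the adduct is held as a mixed ketal, and zinc aromatises it to the chromanol in the same flask, with the C2–O bond never broken. The precursor is a benzoquinone carrying an (R)-3-hydroxy-3-methylpent-4-enyl chain; the dienyl side chain is attached afterwards by Heck coupling at the vinyl group.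

Key step: step 4

Remark: the acid obtained from linalool by loss of acetone is the seven-carbon (R)-4-hydroxy-4-methylhex-5-enoic acid, handled as its γ-lactone and sodium salt; β-homocyclocitral, a commercial flavour chemical, is taken as the side-chain starting material.

**Step 1**
Reactants: 1 (R)-linalool
Product: 2 (5R)-5-methyl-5-vinyltetrahydrofuran-2-ol (lactol of (R)-4-hydroxy-4-methylhex-5-enal, both C2 epimers)
Conditions: O3, CH2Cl2, −78 °C, Sudan Red 7B end point; then Me2S, −78 °C → rt
Reagents that add atoms: ozone, [O-][O+]=O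
Why: Criegee ozonolysis, in which the electron-rich trisubstituted C6=C7 alkene is cleaved far faster than the monosubstituted vinyl group, so that titration to the dye end point stops after one alkene and the γ-hydroxy aldehyde closes to the lactol while the carbinol stereocentre is untouched.

**Step 2**
Reactants: 2 (5R)-5-methyl-5-vinyltetrahydrofuran-2-ol
Product: 3 (R)-5-methyl-5-vinyldihydrofuran-2(3H)-one
Conditions: TEMPO (10 mol %), PhI(OAc)2, CH2Cl2, rt
Reagents that add atoms: none
Why: TEMPO/PhI(OAc)2 (oxoammonium) oxidation turns the lactol C–H into the lactone carbonyl under neutral conditions that leave the vinyl group and the tertiary stereocentre alone.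

**Step 3**
Reactants: 3 (R)-5-methyl-5-vinyldihydrofuran-2(3H)-one; 4 1,4-benzoquinone
Product: 6 (R)-2-(3-hydroxy-3-methylpent-4-en-1-yl)cyclohexa-2,5-diene-1,4-dione, via sodium (R)-4-hydroxy-4-methylhex-5-enoate 5 (not isolated)
Conditions: NaOH (1.05 equiv), H2O, rt; then 4 (3 equiv), AgNO3 (0.2 equiv), (NH4)2S2O8 (slow addition), MeCN/H2O, 60 °C, pH 5–6 held with NaHCO3
Reagents that add atoms: none
Why: Jacobsen–Torssell (Minisci-type) decarboxylative alkylation, in which Ag(II) formed by persulfate oxidises the carboxylate, loss of CO2 gives a nucleophilic primary radical that adds to the electron-poor quinone C=C and the adduct is reoxidised to the alkylquinone; working with the salt near pH 5–6 should keep the γ-hydroxy acid from relactonising, the excess of quinone should limit dialkylation, and the stereocentre lies two carbons from the radical.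

**Step 4**
Reactants: 6 (R)-2-(3-hydroxy-3-methylpent-4-en-1-yl)cyclohexa-2,5-diene-1,4-dione
Product: 9 (R)-2-methyl-2-vinylchroman-6-ol, via cyclic hemiketal 7 (not isolated), via cyclic methyl ketal 8 (not isolated)
Conditions: HC(OMe)3 (3 equiv), TsOH·H2O (2 mol %), CH2Cl2, 0 °C, until 6 is consumed; then Zn dust, AcOH, 0 °C → rt
Reagents that add atoms: none
Why: With a trace of acid the tertiary hydroxyl adds to the neighbouring quinone carbonyl carbon (the future C8a) to give hemiketal 7, which the orthoformate turns into the mixed methyl ketal 8, a quinone monoketal that no longer reverts to the open quinone, and only then does zinc in acetic acid deliver two electrons to the ionised ketal so that methanol is expelled and the ring aromatises. The closest known chemistry is the ketalisation–reduction of γ-hydroxyalkyl trimethylbenzoquinones of the tocopherylquinone type and the reductive aromatisation of quinone monoketals to hydroquinone monoethers, here applied to a quinone without ring methyl groups. The pyran ring is closed in a 6-exo-trig addition to C=O that forms the O1–C8a bond, not by substitution at C2. No stereocentre is created that survives (C8a of 7 and 8 becomes aromatic), and because the C2–O bond of the linalool carbinol is never broken the R configuration cannot be lost by ionisation. The step needs 1,2-addition at C8a in preference to conjugate addition at the free ring carbons and to plain reduction of the quinone; the six-membered tether, the poor Michael-donor character of a tertiary alcohol, the nearly methanol-free medium and the late addition of the reductant are meant to secure this, and once C8a is a ketal carbon the adjacent C5 is no longer a β-position of an enone.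

**Step 5**
Reactants: 9 (R)-2-methyl-2-vinylchroman-6-ol
Product: 10 (R)-tert-butyldimethyl[(2-methyl-2-vinylchroman-6-yl)oxy]silane
Conditions: TBSCl, imidazole, DMF, rt
Reagents that add atoms: tert-butyldimethylsilyl chloride, CC(C)(C)[Si](C)(C)Cl
Why: Imidazole-promoted silylation of the phenol, chosen so that the electron-rich hydroquinone monoether is not oxidised by Ag(I) or Pd(II) in the coupling step.

**Step 6**
Reactants: 11 β-homocyclocitral, (2,6,6-trimethylcyclohex-1-en-1-yl)acetaldehyde
Product: 12 2-(2,6,6-trimethylcyclohex-1-en-1-yl)ethan-1-ol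
Conditions: NaBH4, MeOH, 0 °C
Reagents that add atoms: none
Why: Borohydride reduction of the aldehyde, with the tetrasubstituted ring alkene inert and the cold, near-neutral medium avoiding migration of the β,γ-double bond.

**Step 7**
Reactants: 12 2-(2,6,6-trimethylcyclohex-1-en-1-yl)ethan-1-ol
Product: 13 2-(2-bromoethyl)-1,3,3-trimethylcyclohex-1-ene
Conditions: CBr4, PPh3, CH2Cl2, 0 °C
Reagents that add atoms: carbon tetrabromide, BrC(Br)(Br)Br
Why: Appel reaction, an SN2 displacement of the alkoxyphosphonium ion by bromide at the primary carbon without acid that could disturb the tetrasubstituted alkene.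

**Step 8**
Reactants: 13 2-(2-bromoethyl)-1,3,3-trimethylcyclohex-1-ene; 14 propyne
Product: 18 (Z)-2-(4-iodo-3-methylbut-3-en-1-yl)-1,3,3-trimethylcyclohex-1-ene, via Grignard reagent 15 (not isolated), via alkylcopper 16 (not isolated), via (Z)-alkenylcopper 17 (not isolated)
Conditions: Mg, Et2O, reflux; CuBr·SMe2, Et2O/Me2S, −45 °C; propyne, −25 °C; I2, −50 → 0 °C
Reagents that add atoms: iodine, II
Why: Normant carbocupration, in which the alkylcopper adds syn across propyne with the alkyl group going to the internal carbon and copper to the terminal one, and iodinolysis of the alkenyl–copper bond with retention places iodine cis to the CH2CH2 chain, which is the Z iodide.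

**Step 9**
Reactants: 10 (R)-tert-butyldimethyl[(2-methyl-2-vinylchroman-6-yl)oxy]silane; 18 (Z)-2-(4-iodo-3-methylbut-3-en-1-yl)-1,3,3-trimethylcyclohex-1-ene
Product: 19 (R)-tert-butyldimethyl({2-methyl-2-[(1E,3Z)-4-methyl-6-(2,6,6-trimethylcyclohex-1-en-1-yl)hexa-1,3-dien-1-yl]chroman-6-yl}oxy)silane
Conditions: Pd(OAc)2 (10 mol %), Ag2CO3, DMF, rt → 40 °C, dark
Reagents that add atoms: none
Why: Heck reaction under ligand-free, silver-assisted (Jeffery-type) conditions, in which oxidative addition keeps the Z geometry of the iodide, syn carbopalladation occurs at the terminal CH2 because the quaternary C2 shields the internal carbon, and syn β-hydride elimination, possible only towards the new CH2 since C2 carries no hydrogen, gives the E double bond, while silver removes iodide and suppresses Pd–H readdition and C2 is not touched.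

**Step 10**
Reactants: 19 (R)-tert-butyldimethyl({2-methyl-2-[(1E,3Z)-4-methyl-6-(2,6,6-trimethylcyclohex-1-en-1-yl)hexa-1,3-dien-1-yl]chroman-6-yl}oxy)silane
Product: 20 (R)-2-methyl-2-[(1E,3Z)-4-methyl-6-(2,6,6-trimethylcyclohex-1-en-1-yl)hexa-1,3-dien-1-yl]chroman-6-ol
Conditions: TBAF, AcOH, THF, 0 °C, under argon
Reagents that add atoms: none
Why: Fluoride-induced cleavage of the aryl silyl ether, buffered with acetic acid so that no free phenoxide is exposed to air, with the diene and C2 unaffected.

**Compound list**
1 | (R)-linalool, (3R)-3,7-dimethylocta-1,6-dien-3-ol | C=C[C@@](O)(C)CCC=C(C)C | starting material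
2 | (5R)-5-methyl-5-vinyltetrahydrofuran-2-ol (both C2 epimers) | C=C[C@@]1(C)CCC(O)O1 | intermediate
3 | (R)-5-methyl-5-vinyldihydrofuran-2(3H)-one | C=C[C@@]1(C)CCC(=O)O1 | intermediate
4 | 1,4-benzoquinone | O=C1C=CC(=O)C=C1 | starting material
5 | sodium (R)-4-hydroxy-4-methylhex-5-enoate | C=C[C@@](O)(C)CCC(=O)[O-].[Na+] | intermediate (not isolated)
6 | (R)-2-(3-hydroxy-3-methylpent-4-en-1-yl)cyclohexa-2,5-diene-1,4-dione | C=C[C@@](O)(C)CCC1=CC(=O)C=CC1=O | intermediate
7 | (2R)-8a-hydroxy-2-methyl-2-vinyl-3,4-dihydro-2H-chromen-6(8aH)-one (both C8a epimers) | C=C[C@@]1(C)CCC2=CC(=O)C=CC2(O)O1 | intermediate (not isolated)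
8 | (2R)-8a-methoxy-2-methyl-2-vinyl-3,4-dihydro-2H-chromen-6(8aH)-one (both C8a epimers) | C=C[C@@]1(C)CCC2=CC(=O)C=CC2(OC)O1 | intermediate (not isolated)
9 | (R)-2-methyl-2-vinylchroman-6-ol | C=C[C@@]1(C)CCc2cc(O)ccc2O1 | intermediate
10 | (R)-tert-butyldimethyl[(2-methyl-2-vinylchroman-6-yl)oxy]silane | C=C[C@@]1(C)CCc2cc(O[Si](C)(C)C(C)(C)C)ccc2O1 | intermediate
11 | β-homocyclocitral, (2,6,6-trimethylcyclohex-1-en-1-yl)acetaldehyde | CC1=C(CC=O)C(C)(C)CCC1 | starting material
12 | 2-(2,6,6-trimethylcyclohex-1-en-1-yl)ethan-1-ol | CC1=C(CCO)C(C)(C)CCC1 | intermediate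
13 | 2-(2-bromoethyl)-1,3,3-trimethylcyclohex-1-ene | CC1=C(CCBr)C(C)(C)CCC1 | intermediate
14 | propyne | CC#C | starting material
15 | [2-(2,6,6-trimethylcyclohex-1-en-1-yl)ethyl]magnesium bromide | CC1=C(CC[Mg]Br)C(C)(C)CCC1 | intermediate (not isolated)
16 | [2-(2,6,6-trimethylcyclohex-1-en-1-yl)ethyl]copper (MgBr2·SMe2 complex) | CC1=C(CC[Cu])C(C)(C)CCC1 | intermediate (not isolated)
17 | [(Z)-2-methyl-4-(2,6,6-trimethylcyclohex-1-en-1-yl)but-1-en-1-yl]copper | CC1=C(CC/C(C)=C\[Cu])C(C)(C)CCC1 | intermediate (not isolated)
18 | (Z)-2-(4-iodo-3-methylbut-3-en-1-yl)-1,3,3-trimethylcyclohex-1-ene | CC1=C(CC/C(C)=C\I)C(C)(C)CCC1 | intermediate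
19 | (R)-tert-butyldimethyl({2-methyl-2-[(1E,3Z)-4-methyl-6-(2,6,6-trimethylcyclohex-1-en-1-yl)hexa-1,3-dien-1-yl]chroman-6-yl}oxy)silane | CC1=C(CC/C(C)=C\C=C\[C@@]2(C)CCc3cc(O[Si](C)(C)C(C)(C)C)ccc3O2)C(C)(C)CCC1 | intermediate
20 | (R)-2-methyl-2-[(1E,3Z)-4-methyl-6-(2,6,6-trimethylcyclohex-1-en-1-yl)hexa-1,3-dien-1-yl]chroman-6-ol | CC1=C(CC/C(C)=C\C=C\[C@@]2(C)CCc3cc(O)ccc3O2)C(C)(C)CCC1 | target

Total step count: 10
Longest linear sequence: 7 steps (steps 1, 2, 3, 4, 5, 9, 10); the side-chain iodide is made in 3 steps (6, 7, 8).

**Steps most likely to fail**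

1. Step 4. Conjugate addition of the tethered hydroxyl or of liberated methanol to the unsubstituted quinone ring may outrun ketal formation. The acid needed for ketal exchange may also ionise the allylic tertiary alcohol, or the ketal may open during reduction, so that only ring-opened hydroquinone material is obtained.
Fallback: it sets out from 6 and comes back at 9, forming the O1–C2 bond under catalyst control instead of the O1–C8a bond. Reduction of 6 with aqueous Na2S2O4 (EtOAc/H2O) should give (R)-2-(3-hydroxy-3-methylpent-4-en-1-yl)benzene-1,4-diol F1. Exhaustive acetylation (Ac2O, Et3N, DMAP, CH2Cl2) should give (R)-2-(3-acetoxy-3-methylpent-4-en-1-yl)-1,4-phenylene diacetate F2. Brief methanolysis of the two aryl acetates (K2CO3, degassed MeOH, 0 °C) should leave (R)-5-(2,5-dihydroxyphenyl)-3-methylpent-1-en-3-yl acetate F3. Palladium-catalysed asymmetric allylic etherification (Pd2(dba)3·CHCl3, Trost DACH-phenyl ligand, AcOH, CH2Cl2, rt) should then close the chroman through a π-allyl complex to give 9. The configuration at C2 would be set by the ligand, not by linalool, and the ligand antipode that delivers R would have to be identified in a first run.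

2. Step 3. Relactonisation of the γ-hydroxy acid as the medium acidifies may remove the radical precursor before decarboxylation, and sulfate radical may attack the vinyl group.
Fallback: it sets out from 1 and comes back at 6, masking the hydroxyl from the start so that no lactol or lactone can form. Silylation of 1 (TESOTf, 2,6-lutidine, CH2Cl2, −78 °C) should give (R)-[(3,7-dimethylocta-1,6-dien-3-yl)oxy]triethylsilane F4. Selective ozonolysis as in step 1 should give (R)-4-methyl-4-[(triethylsilyl)oxy]hex-5-enal F5. Pinnick oxidation (NaClO2, NaH2PO4, 2-methyl-2-butene, t-BuOH/H2O) should give (R)-4-methyl-4-[(triethylsilyl)oxy]hex-5-enoic acid F6. The silver/persulfate alkylation of 4 under ordinary acidic conditions should give (R)-2-{3-methyl-3-[(triethylsilyl)oxy]pent-4-en-1-yl}cyclohexa-2,5-diene-1,4-dione F7. HF·pyridine in MeCN at 0 °C should then release 6; any silyl ether lost after the coupling already gives 6.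

3. Step 9. Readdition of palladium hydride may scramble the diene geometry, Pd(0) may ionise the tertiary allylic aryl ether (racemisation or ring opening), or insertion into the hindered vinyl group may be too slow.
Fallback: it sets out from 10 and comes back at 19, replacing the Heck reaction by a cross-coupling in which both alkene geometries are fixed beforehand. Lemieux–Johnson cleavage of the vinyl group of 10 (cat. OsO4, NaIO4, 2,6-lutidine, dioxane/H2O) should give (R)-6-[(tert-butyldimethylsilyl)oxy]-2-methylchroman-2-carbaldehyde F8. Takai–Utimoto boryl-olefination (CrCl2, LiI, Cl2CHBpin, THF) should give (R,E)-tert-butyldimethyl({2-methyl-2-[2-(4,4,5,5-tetramethyl-1,3,2-dioxaborolan-2-yl)vinyl]chroman-6-yl}oxy)silane F9. Suzuki–Miyaura coupling of F9 with 18 (Pd(PPh3)4, aqueous K3PO4, THF, rt) should give 19 with retention at both double bonds.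

**Further compounds**
F1 | step 4 | (R)-2-(3-hydroxy-3-methylpent-4-en-1-yl)benzene-1,4-diol | C=C[C@@](O)(C)CCc1cc(O)ccc1O
F2 | step 4 | (R)-2-(3-acetoxy-3-methylpent-4-en-1-yl)-1,4-phenylene diacetate | C=C[C@@](OC(C)=O)(C)CCc1cc(OC(C)=O)ccc1OC(C)=O
F3 | step 4 | (R)-5-(2,5-dihydroxyphenyl)-3-methylpent-1-en-3-yl acetate | C=C[C@@](OC(C)=O)(C)CCc1cc(O)ccc1O
F4 | step 3 | (R)-[(3,7-dimethylocta-1,6-dien-3-yl)oxy]triethylsilane | C=C[C@@](O[Si](CC)(CC)CC)(C)CCC=C(C)C
F5 | step 3 | (R)-4-methyl-4-[(triethylsilyl)oxy]hex-5-enal | C=C[C@@](O[Si](CC)(CC)CC)(C)CCC=O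
F6 | step 3 | (R)-4-methyl-4-[(triethylsilyl)oxy]hex-5-enoic acid | C=C[C@@](O[Si](CC)(CC)CC)(C)CCC(=O)O
F7 | step 3 | (R)-2-{3-methyl-3-[(triethylsilyl)oxy]pent-4-en-1-yl}cyclohexa-2,5-diene-1,4-dione | C=C[C@@](O[Si](CC)(CC)CC)(C)CCC1=CC(=O)C=CC1=O
F8 | step 9 | (R)-6-[(tert-butyldimethylsilyl)oxy]-2-methylchroman-2-carbaldehyde | O=C[C@@]1(C)CCc2cc(O[Si](C)(C)C(C)(C)C)ccc2O1
F9 | step 9 | (R,E)-tert-butyldimethyl({2-methyl-2-[2-(4,4,5,5-tetramethyl-1,3,2-dioxaborolan-2-yl)vinyl]chroman-6-yl}oxy)silane | CC1(C)OB(/C=C/[C@@]2(C)CCc3cc(O[Si](C)(C)C(C)(C)C)ccc3O2)OC1(C)C
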